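**Retrosynthetic overview**

1. The C5 methoxy group comes from O-methylation of a tertiary quinol, and the C5 allyl group from face-selective allylboration of the C5 carbonyl of a 5,6-o-quinone; the C6 carbonyl is deactivated by O1 as a vinylogous ester. The quinone comes from the 5,6-catechol, carried as its dibenzyl ether.
2. The C3 methyl is the reduced ester carbon of a trans methyl 2-aryl-2,3-dihydrobenzofuran-3-carboxylate.
3. Feature on which the route rests (benzofuran numbering): C3 carries the ring carbon C3a and a one-carbon branch, next to the aryl-bearing C2 on O1. That pattern results when ring A of a flavanone moves from the ketone carbon to the neighbouring CH2, so ring O1–C2–C3–C3a–C7a is cut at C3–C3a back to the pyranone of a (2S)-6,7-dioxygenated flavanone.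
4. The flavanone comes from a chromone and 3,4,5-trimethoxyphenylboronic acid (catalytic asymmetric 1,4-addition sets C2); the chromone comes from a 2-hydroxyacetophenone and DMF dimethyl acetal.
5. Ring order: benzene ring bought, pyranone closed (step 2), pyranone contracted to the dihydrofuran (step 4), benzene ring dearomatised to the dienone last (steps 9–11).

Key step: step 4

Remark: the catechol is carried as two benzyl ethers rather than a methylenedioxy bridge, because a Lewis acid able to open the bridge would also threaten the aryl methyl ethers and the benzylic C2–O1 bond. The antipodes of the two chiral catalysts (steps 3 and 10) are assigned by analogy with the closest substrate classes, and the mirror-image catalyst would be used if a first run showed the opposite sense. Diisopropyl allylboronate 15 is treated as a purchasable reagent.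

**Route**

Step 1
Reactants: 1 2′,4′,5′-trihydroxyacetophenone
Product: 2 1-[4,5-bis(benzyloxy)-2-hydroxyphenyl]ethan-1-one
Conditions: BnBr (2.1 equiv), K2CO3 (2.2 equiv), DMF, argon, 20 °C
Reagents that add atoms: benzyl bromide, BrCc1ccccc1
Why: Williamson etherification; the 2-OH is hydrogen-bonded to the acetyl carbonyl and is the least nucleophilic, so the 4- and 5-OH should be benzylated.

Step 2
Reactants: 2 1-[4,5-bis(benzyloxy)-2-hydroxyphenyl]ethan-1-one; 3 N,N-dimethylformamide dimethyl acetal
Product: 5 6,7-bis(benzyloxy)-4H-chromen-4-one, via (E)-enaminone 4 (not isolated)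
Conditions: 3 (2 equiv), PhMe, 100 °C; then conc. HCl, CH2Cl2, 20 °C
Reagents that add atoms: none
Why: Enaminone condensation of the methyl ketone with the formamide acetal, then acid-promoted addition of the phenol to the β-carbon and loss of dimethylamine (chromone synthesis); benzyl ethers tolerate both stages.

Step 3
Reactants: 5 6,7-bis(benzyloxy)-4H-chromen-4-one; 6 3,4,5-trimethoxyphenylboronic acid
Product: 7 (2S)-6,7-bis(benzyloxy)-2-(3,4,5-trimethoxyphenyl)-2,3-dihydro-4H-chromen-4-one
Conditions: Pd(OCOCF3)2 (5 mol %), (R)-4-tert-butyl-2-(pyridin-2-yl)-4,5-dihydrooxazole (6 mol %), NH4PF6 (30 mol %), H2O (5 equiv), ClCH2CH2Cl, 60 °C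
Reagents that add atoms: none
Why: Asymmetric conjugate addition of an arylboronic acid to a chromone by a cationic divalent palladium pyridine-oxazoline catalyst (transmetalation, insertion of C2=C3 into the aryl–Pd bond, protonolysis of the palladium enolate); the tert-butyl group of the ligand shields one face of the bound chromone and should set C2 as S.

Step 4
Reactants: 7 (2S)-6,7-bis(benzyloxy)-2-(3,4,5-trimethoxyphenyl)-2,3-dihydro-4H-chromen-4-one
Product: 9 methyl (2S,3S)-5,6-bis(benzyloxy)-2-(3,4,5-trimethoxyphenyl)-2,3-dihydro-1-benzofuran-3-carboxylate, via methyl enol ether 8 (not isolated)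
Conditions: PhI(OAc)2 (1.2 equiv), conc. H2SO4 (0.5 equiv), HC(OMe)3, 20 °C; then aq. NaHCO3
Reagents that add atoms: trimethyl orthoformate, COC(OC)OC; water, O
Why: Acid and orthoformate turn the C4 ketone into methyl enol ether 8; PhI(OAc)2 then attacks C3 on the face anti to the C2 aryl group while methanol adds to C4, giving a C4 dimethyl ketal whose equatorial C3–I bond lies antiperiplanar to the C4–C4a bond. Ring A carbon C4a shifts from C4 to C3 with inversion as iodobenzene leaves, through a bridged phenonium-type transition state, and the dialkoxycarbenium ion left at C4 is hydrolysed to the methyl ester on work-up. The closest known reaction type is the oxidative rearrangement of flavanones with trivalent iodine in trimethyl orthoformate to trans methyl 2-aryl-2,3-dihydrobenzofuran-3-carboxylates. The one ring closed, O1–C2–C3–C3a–C7a, arises by ring contraction (the 1,2-aryl shift makes C3–C3a as C4–C4a breaks), not by cyclisation of an open chain. The new C3 centre is controlled by C2, since anti iodination followed by inversion places the ester trans to the aryl group, and trans is also the thermodynamic epimer of this epimerisable centre; C2 itself is not touched. The step needs ring A to migrate in preference to the C2 aryl group and faster than dehydrogenation to the flavone: the two methoxy groups on C4 push the shift, C4a is para to the 7-benzyloxy oxygen and ortho to O1, and the 3,4,5-trimethoxyphenyl group is a poor migrating group that cannot align with the equatorial C3–I bond.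

Step 5
Reactants: 9 methyl (2S,3S)-5,6-bis(benzyloxy)-2-(3,4,5-trimethoxyphenyl)-2,3-dihydro-1-benzofuran-3-carboxylate
Product: 10 [(2S,3R)-5,6-bis(benzyloxy)-2-(3,4,5-trimethoxyphenyl)-2,3-dihydro-1-benzofuran-3-yl]methanol
Conditions: LiAlH4, THF, 0 °C
Reagents that add atoms: none
Why: Hydride reduction of the ester to the primary alcohol; C3 keeps its geometry (the descriptor changes by priority only) and benzyl and methyl ethers are inert.

Step 6
Reactants: 10 [(2S,3R)-5,6-bis(benzyloxy)-2-(3,4,5-trimethoxyphenyl)-2,3-dihydro-1-benzofuran-3-yl]methanol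
Product: 11 [(2S,3R)-5,6-bis(benzyloxy)-2-(3,4,5-trimethoxyphenyl)-2,3-dihydro-1-benzofuran-3-yl]methyl methanesulfonate
Conditions: MsCl, Et3N, CH2Cl2, 0 °C
Reagents that add atoms: methanesulfonyl chloride, CS(=O)(=O)Cl
Why: Sulfonylation of an unhindered primary alcohol; no stereocentre is involved.

Step 7
Reactants: 11 [(2S,3R)-5,6-bis(benzyloxy)-2-(3,4,5-trimethoxyphenyl)-2,3-dihydro-1-benzofuran-3-yl]methyl methanesulfonate
Product: 12 (2S,3S)-5,6-bis(benzyloxy)-3-methyl-2-(3,4,5-trimethoxyphenyl)-2,3-dihydro-1-benzofuran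
Conditions: LiEt3BH, THF, 0 to 20 °C
Reagents that add atoms: none
Why: SN2 displacement of the primary mesylate by hydride; the reagent is nucleophilic and only weakly basic, so elimination towards C3 should not compete and the trans C2/C3 relationship is kept.

Step 8
Reactants: 12 (2S,3S)-5,6-bis(benzyloxy)-3-methyl-2-(3,4,5-trimethoxyphenyl)-2,3-dihydro-1-benzofuran
Product: 13 (2S,3S)-3-methyl-2-(3,4,5-trimethoxyphenyl)-2,3-dihydro-1-benzofuran-5,6-diol
Conditions: H2 (1 atm), 10% Pd/C, EtOAc, 20 °C; filtered under argon and used at once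
Reagents that add atoms: none
Why: Hydrogenolysis of benzyl aryl ethers under neutral conditions, which should spare the aryl methyl ethers and the slower-reacting benzylic C2–O1 bond of the dihydrofuran.

Step 9
Reactants: 13 (2S,3S)-3-methyl-2-(3,4,5-trimethoxyphenyl)-2,3-dihydro-1-benzofuran-5,6-diol
Product: 14 (2S,3S)-3-methyl-2-(3,4,5-trimethoxyphenyl)-2,3-dihydro-1-benzofuran-5,6-dione
Conditions: Ag2O, Na2SO4, Et2O, 0 °C, dark; filtered cold and used at once
Reagents that add atoms: none
Why: Two-electron oxidation of a catechol to the o-quinone by Ag2O in a neutral, dry medium; the quinone is stabilised by O1 as a vinylogous ester and is kept cold and free of acid and base to avoid tautomerisation through C3–H.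

Step 10
Reactants: 14 (2S,3S)-3-methyl-2-(3,4,5-trimethoxyphenyl)-2,3-dihydro-1-benzofuran-5,6-dione; 15 diisopropyl allylboronate
Product: 17 (2S,3S,5R)-5-allyl-5-hydroxy-3-methyl-2-(3,4,5-trimethoxyphenyl)-2,3-dihydro-1-benzofuran-6(5H)-one, via diisopropyl borate ester 16 (not isolated)
Conditions: 15 (1.5 equiv), (S)-3,3′-dibromo-1,1′-bi-2-naphthol (15 mol %), PhCF3/PhMe 3:1, −35 °C; then pH 7 buffer
Reagents that add atoms: none
Why: Proposed new method: the chiral diol exchanges one isopropoxy group on boron to give a more Lewis acidic, hydrogen-bonded mixed boronate, which binds the C5 carbonyl (the more electrophilic one, since C6 is a vinylogous ester carbonyl through O1–C7a=C7) and transfers allyl through a closed six-membered chair transition state, so that addition is 1,2 and the binaphthyl wall, not the remote C2/C3 centres, should select the C5 face syn to the C2 aryl group (5R); the closest known reaction type is the chiral-biphenol-catalysed asymmetric allylboration of ketones and of cyclic 1,2-dicarbonyl compounds such as isatins.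

Step 11
Reactants: 17 (2S,3S,5R)-5-allyl-5-hydroxy-3-methyl-2-(3,4,5-trimethoxyphenyl)-2,3-dihydro-1-benzofuran-6(5H)-one
Product: 18 (2S,3S,5R)-5-allyl-5-methoxy-3-methyl-2-(3,4,5-trimethoxyphenyl)-2,3-dihydro-1-benzofuran-6(5H)-one
Conditions: NaN(SiMe3)2 (1.05 equiv), THF, −78 °C; then MeOTf (1.5 equiv), −78 to −40 °C; Et3N, aq. NaHCO3
Reagents that add atoms: methyl trifluoromethanesulfonate, COS(=O)(=O)C(F)(F)F
Why: O-alkylation of the tertiary sodium alkoxide with a very reactive methylating agent (Williamson type); the C5–O bond is not broken, so C5 stays R, and the low temperature should keep the alkoxide from shifting its allyl group by anionic oxy-Cope rearrangement.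

**Compound list**

1 | 2′,4′,5′-trihydroxyacetophenone | CC(=O)c1cc(O)c(O)cc1O | starting material
2 | 1-[4,5-bis(benzyloxy)-2-hydroxyphenyl]ethan-1-one | CC(=O)c1cc(OCc2ccccc2)c(OCc2ccccc2)cc1O | intermediate
3 | N,N-dimethylformamide dimethyl acetal | COC(OC)N(C)C | starting material
4 | (E)-1-[4,5-bis(benzyloxy)-2-hydroxyphenyl]-3-(dimethylamino)prop-2-en-1-one | CN(C)/C=C/C(=O)c1cc(OCc2ccccc2)c(OCc2ccccc2)cc1O | intermediate
5 | 6,7-bis(benzyloxy)-4H-chromen-4-one | O=c1ccoc2cc(OCc3ccccc3)c(OCc3ccccc3)cc12 | intermediate
6 | 3,4,5-trimethoxyphenylboronic acid | COc1cc(B(O)O)cc(OC)c1OC | starting material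
7 | (2S)-6,7-bis(benzyloxy)-2-(3,4,5-trimethoxyphenyl)-2,3-dihydro-4H-chromen-4-one | c12cc(OCc3ccccc3)c(OCc3ccccc3)cc1O[C@H](c1cc(OC)c(OC)c(OC)c1)CC2=O | intermediate
8 | (2S)-6,7-bis(benzyloxy)-4-methoxy-2-(3,4,5-trimethoxyphenyl)-2H-chromene | c12cc(OCc3ccccc3)c(OCc3ccccc3)cc1O[C@H](c1cc(OC)c(OC)c(OC)c1)C=C2OC | intermediate
9 | methyl (2S,3S)-5,6-bis(benzyloxy)-2-(3,4,5-trimethoxyphenyl)-2,3-dihydro-1-benzofuran-3-carboxylate | c12cc(OCc3ccccc3)c(OCc3ccccc3)cc1O[C@H](c1cc(OC)c(OC)c(OC)c1)[C@H]2C(=O)OC | intermediate
10 | [(2S,3R)-5,6-bis(benzyloxy)-2-(3,4,5-trimethoxyphenyl)-2,3-dihydro-1-benzofuran-3-yl]methanol | c12cc(OCc3ccccc3)c(OCc3ccccc3)cc1O[C@H](c1cc(OC)c(OC)c(OC)c1)[C@H]2CO | intermediate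
11 | [(2S,3R)-5,6-bis(benzyloxy)-2-(3,4,5-trimethoxyphenyl)-2,3-dihydro-1-benzofuran-3-yl]methyl methanesulfonate | c12cc(OCc3ccccc3)c(OCc3ccccc3)cc1O[C@H](c1cc(OC)c(OC)c(OC)c1)[C@H]2COS(C)(=O)=O | intermediate
12 | (2S,3S)-5,6-bis(benzyloxy)-3-methyl-2-(3,4,5-trimethoxyphenyl)-2,3-dihydro-1-benzofuran | c12cc(OCc3ccccc3)c(OCc3ccccc3)cc1O[C@H](c1cc(OC)c(OC)c(OC)c1)[C@H]2C | intermediate
13 | (2S,3S)-3-methyl-2-(3,4,5-trimethoxyphenyl)-2,3-dihydro-1-benzofuran-5,6-diol | c12cc(O)c(O)cc1O[C@H](c1cc(OC)c(OC)c(OC)c1)[C@H]2C | intermediate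
14 | (2S,3S)-3-methyl-2-(3,4,5-trimethoxyphenyl)-2,3-dihydro-1-benzofuran-5,6-dione | O=C1C=C2C(=CC1=O)O[C@H](c1cc(OC)c(OC)c(OC)c1)[C@H]2C | intermediate
15 | diisopropyl allylboronate (allyldiisopropoxyborane) | C=CCB(OC(C)C)OC(C)C | starting material
16 | diisopropyl (2S,3S,5R)-5-allyl-3-methyl-6-oxo-2-(3,4,5-trimethoxyphenyl)-2,3,5,6-tetrahydro-1-benzofuran-5-yl borate | C=CC[C@@]1(OB(OC(C)C)OC(C)C)C=C2C(=CC1=O)O[C@H](c1cc(OC)c(OC)c(OC)c1)[C@H]2C | intermediate
17 | (2S,3S,5R)-5-allyl-5-hydroxy-3-methyl-2-(3,4,5-trimethoxyphenyl)-2,3-dihydro-1-benzofuran-6(5H)-one | C=CC[C@@]1(O)C=C2C(=CC1=O)O[C@H](c1cc(OC)c(OC)c(OC)c1)[C@H]2C | intermediate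
18 | (2S,3S,5R)-5-allyl-5-methoxy-3-methyl-2-(3,4,5-trimethoxyphenyl)-2,3-dihydro-1-benzofuran-6(5H)-one | C=CC[C@@]1(OC)C=C2C(=CC1=O)O[C@H](c1cc(OC)c(OC)c(OC)c1)[C@H]2C | target

**Step count**

Total steps: 11. Longest linear sequence: 11 steps (from 1 to 18).

**Steps most likely to fail**

1. Step 10 (allylboration of the o-quinone). The catalyst has to tell a vinyl flank from an acyl flank at C5 and the substrate offers no bias of its own, so facial selectivity may be poor. An uncatalysed background addition may erode it further, and the quinone may tautomerise through C3–H towards the aromatic benzofuran diol before it is captured. The fallback uses known chemistry without facial control and sets out from quinone 14. Allylindium sesquibromide (C3H5)3In2Br3, preformed from allyl bromide and indium powder in DMF and decanted from the metal, is added at −40 °C. It should add 1,2 to the same C5 carbonyl and give quinol 17 together with its C5 epimer, (2S,3S,5S)-5-allyl-5-hydroxy-3-methyl-2-(3,4,5-trimethoxyphenyl)-2,3-dihydro-1-benzofuran-6(5H)-one F1. The two diastereomers are separated by preparative HPLC and the route is rejoined at 17.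

2. Step 4 (ring contraction). The C2 aryl group may migrate instead of ring A, the iodane may dehydrogenate the enol ether to the flavone, the acid may open the pyranone to the chalcone and erode the C2 configuration, or the iodane may attack the electron-rich aryl rings. The fallback makes the same C3–C3a bond through a carbene instead of an iodane and sets out from flavanone 7. The lithium enolate (LiN(SiMe3)2, THF, −78 °C) is acylated with 2,2,2-trifluoroethyl trifluoroacetate to (2S)-6,7-bis(benzyloxy)-3-(trifluoroacetyl)-2-(3,4,5-trimethoxyphenyl)chroman-4-one F2. Detrifluoroacetylative diazo transfer (MsN3, Et3N, MeCN) then gives (2R)-6,7-bis(benzyloxy)-3-diazo-2-(3,4,5-trimethoxyphenyl)chroman-4-one F3, in which the descriptor changes by priority only. Photolysis in MeOH (Wolff rearrangement: ring A migrates to the carbene carbon and methanol traps the ketene) should give ester 9 mixed with its cis epimer, methyl (2S,3R)-5,6-bis(benzyloxy)-2-(3,4,5-trimethoxyphenyl)-2,3-dihydro-1-benzofuran-3-carboxylate F4. Brief treatment with NaOMe in MeOH equilibrates F4 to the trans ester, and the route is rejoined at 9.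

3. Step 11 (O-methylation of the tertiary quinol). The alkoxide may shift its allyl group to C3a by anionic oxy-Cope rearrangement or lose it by retro-allylation before it is methylated, and the vinylogous ester oxygen may be methylated instead. The fallback uses the allyl shift on purpose and sets out from quinol 17. KH and 18-crown-6 in THF at 0 °C should move the allyl group suprafacially from C5 to C3a, and work-up with aq. NH4Cl gives the diosphenol (2S,3S,3aS)-3a-allyl-5-hydroxy-3-methyl-2-(3,4,5-trimethoxyphenyl)-3,3a-dihydro-1-benzofuran-6(2H)-one F5. K2CO3 and Me2SO4 in acetone methylate its acidic enol to (2S,3S,3aS)-3a-allyl-5-methoxy-3-methyl-2-(3,4,5-trimethoxyphenyl)-3,3a-dihydro-1-benzofuran-6(2H)-one F6. Gentle heating in toluene should then return the allyl group to the same face of C5 by Cope rearrangement and give 18 with the 5R configuration. Heating is stopped at that point, because the dienone can go on to the aryl allyl ether by retro-Claisen rearrangement.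

**Further compounds**

F1 | step 10 | (2S,3S,5S)-5-allyl-5-hydroxy-3-methyl-2-(3,4,5-trimethoxyphenyl)-2,3-dihydro-1-benzofuran-6(5H)-one | C=CC[C@]1(O)C=C2C(=CC1=O)O[C@H](c1cc(OC)c(OC)c(OC)c1)[C@H]2C
F2 | step 4 | (2S)-6,7-bis(benzyloxy)-3-(trifluoroacetyl)-2-(3,4,5-trimethoxyphenyl)chroman-4-one | c12cc(OCc3ccccc3)c(OCc3ccccc3)cc1O[C@H](c1cc(OC)c(OC)c(OC)c1)C(C(=O)C(F)(F)F)C2=O
F3 | step 4 | (2R)-6,7-bis(benzyloxy)-3-diazo-2-(3,4,5-trimethoxyphenyl)chroman-4-one | c12cc(OCc3ccccc3)c(OCc3ccccc3)cc1O[C@H](c1cc(OC)c(OC)c(OC)c1)C(=[N+]=[N-])C2=O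
F4 | step 4 | methyl (2S,3R)-5,6-bis(benzyloxy)-2-(3,4,5-trimethoxyphenyl)-2,3-dihydro-1-benzofuran-3-carboxylate | c12cc(OCc3ccccc3)c(OCc3ccccc3)cc1O[C@H](c1cc(OC)c(OC)c(OC)c1)[C@@H]2C(=O)OC
F5 | step 11 | (2S,3S,3aS)-3a-allyl-5-hydroxy-3-methyl-2-(3,4,5-trimethoxyphenyl)-3,3a-dihydro-1-benzofuran-6(2H)-one | OC1=C[C@]2(CC=C)[C@H](C)[C@@H](c3cc(OC)c(OC)c(OC)c3)OC2=CC1=O
F6 | step 11 | (2S,3S,3aS)-3a-allyl-5-methoxy-3-methyl-2-(3,4,5-trimethoxyphenyl)-3,3a-dihydro-1-benzofuran-6(2H)-one | COC1=C[C@]2(CC=C)[C@H](C)[C@@H](c3cc(OC)c(OC)c(OC)c3)OC2=CC1=O
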